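Slowness is what to watch here: the theta run has 70.3% of target after 2.00 min and is still climbing at 8.00 min, where it reads 82.5%.

| flask | starting material | second substrate | partner | free catalyst | added ligand | remark | time |
|---|---|---|---|---|---|---|---|
| theta | 0.012 M | 0.50 equiv | 1.2 equiv | 15 mol% | 7 mM | run made earlier |  |
| beta | 0.018 M | 0.50 equiv | 1.2 equiv | 15 mol% | 7 mM | run made earlier |  |
| elm | 0.012 M (fed, over 15 s) | 0.500 equiv | 1.20 equiv | 15 mol% | 7.0 mM | all else is in the flask from the start; the feed brings no volume worth counting | 12 min |
| alder | 0.012 M | 0.500 equiv | 1.20 equiv (fed, over 2.5 min) | 15 mol% | 7.0 mM | all else is in the flask from the start; the feed brings no volume worth counting | 12 min |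
| ash | 0.012 M | 0.500 equiv | 1.20 equiv | 15 mol% | 7.0 mM | everything together at the start | 12 min |
| maple | 0.012 M (fed, over 2.5 min) | 0.500 equiv | 1.20 equiv | 15 mol% | 7.0 mM | all else is in the flask from the start; the feed brings no volume worth counting | 12 min |

theta run (percent of the starting material charged)

| time / min | target / % |
|---|---|
| 0.667 | 51.6 |
| 2.00 | 70.3 |
| 3.00 | 75.6 |
| 5.00 | 79.3 |
| 8.00 | 82.5 |

beta run (percent of the starting material charged)

| time / s | target / % |
|---|---|
| 10.0 | 32.3 |
| 20.0 | 50.9 |
| 30.0 | 60.3 |
| 50.0 | 71.7 |
| 80.0 | 78.2 |

(standard deviation of a reading: 0.3 percentage points)

- the numbers in the tables scatter by 0.3 percentage points (one standard deviation)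

- the flask that comes out highest in amount of target, in percent of the starting material charged, or "all alike" when all lie within 1.5 percentage points (elm / alder / ash / maple / all alike)
- target at the end, in percent of the starting material charged, elm
- target at the end, in percent of the starting material charged, alder
- target at the end, in percent of the starting material charged, ash
- target at the end, in percent of the starting material charged, maple

A bench rule says that a recipe set in equivalents and mol%, when concentrated, keeps its yields and changes its clock: equal yield falls at equal concentration times time. This pair of runs tests that directly. Two ratios match:

c(starting material), beta over theta: 1.50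
time, theta over beta: 1.50

So beta at 80.0 s should match theta at 2.00 min. But beta reads 78.2% against 70.3%, ahead by 7.9 percentage points, with a scatter of 0.3 points. The rule stops here. One charge did not scale: added ligand stood at 7 mM in both runs.

Suppose starting material and added ligand compete for free catalyst. Divide one capture rate by the other, and free catalyst and time drop out. Up to a constant, what remains is the capture ratio:

ρ = c(starting material) / c(added ligand)
theta: ρ = 1.71
beta: ρ = 2.57

We carry this capture ratio. Beta has the higher ρ and the higher reading at the matched time.

Ash and alder start at theta's ρ. In elm and maple, starting material enters a flask already holding ligand, so ρ starts from nothing. With ligand counted at its charge and no fed starting material counted as used, elm comes to theta's ρ at 15 s, but maple by then has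

ρ ≤ 0.171

which is lower. Our reckoning gives an order and no percentages: ash first, alder close by, then elm, then maple.

The forecast names ash highest, with elm 84.3%, alder 84.8%, ash 85% and maple 78%. Its ground for the feeds differs from ours: “Feeding the starting material lets the second substrate consume partner first.”

The flasks give elm 78.6%, alder 80.6%, ash 82.9% and maple 74.7%, so ash stands highest, and elm lies 5.7 points under the forecast.

    free catalyst + added ligand ⇌ idle complex (K = 4200 /M, k = 20.0 /M/s)
    partner + catalyst intermediate A → free catalyst + target (k = 21.0 /M/s)
    starting material + free catalyst ⇌ catalyst intermediate A (K = 13000 /M, k = 88.0 /M/s)
    partner + catalyst intermediate B → free catalyst + second product (k = 2.10 /M/s)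
    starting material + target → side product (k = 0.170 /M/s)
    second substrate + free catalyst ⇌ catalyst intermediate B (K = 400 /M, k = 4.10 /M/s)

The ratio of the two forward capture constants, a selectivity factor, is 4.40. Times ρ, it gives 7.54 for ash at the start: the rate at which starting material takes free catalyst over the rate at which added ligand takes it, forward steps alone. The neighbouring flask repeats ash with 0.048 M of starting material, equivalents and loadings held, and added ligand at 7.0 mM. There ρ is 6.86 and the same rate ratio at the start is 30.2. That flask gives 94.3% of target and 5.69% of side product, in percent of the starting material charged.

(The data were generated by integration for substances that don't exist, noise included.)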